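How much complex with one exchanged stands at the end of each of the three new flasks, and does more incoming ligand leave more of it or less?

| flask | starting complex | incoming ligand | remark | time |
|---|---|---|---|---|
| spring | 0.30 M | 0.21 M | run made earlier |  |
| summer | 0.30 M | 1.8 M | run made earlier |  |
| Tuesday's | 0.30 M | 0.150 M |  | 30 h |
| Thursday's | 0.30 M | 0.360 M |  | 30 h |
| Monday's | 0.30 M | 1.20 M |  | 30 h |

| run | time / h | complex with one exchanged / % | starting complex / % |
|---|---|---|---|
| spring | 1.00 | 29 | 66 |
| spring | 3.00 | 28 | 63 |
| spring | 6.00 | 20 | 60 |
| spring | 10.0 | 18 | 58 |
| spring | 12.0 | 13 | 59 |
| spring | 15.0 | 14 | 55 |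
| spring | 20.0 | 9 | 57 |
| summer | 1.50 | 31 | 13 |
| summer | 2.50 | 31 | 16 |
| summer | 4.00 | 31 | 14 |
| summer | 6.00 | 27 | 12 |
| summer | 10.0 | 22 | 9 |
| summer | 15.0 | 22 | 9 |
| summer | 20.0 | 15 | 11 |

(readings scatter by 2 percentage points)

1. complex with one exchanged at the end, in percent of the starting complex charged, for each flask in turn (Tuesday's, Thursday's, Monday's)



Two chemists read these runs differently. The first sees the complex with one exchanged as a link in a chain: incoming ligand makes it and incoming ligand passes it on, so its fall should quicken in step with the ligand. Her evidence is that the summer run held 8.57 times the ligand of the spring run, yet its highest reading is 31% against 29% in spring. The spring readings halve in 11.3 h, so she scales that to 1.97 h for Monday's flask and expects it to end lowest.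

The second chemist measures what she scales. He defines the fade half-life, the time in which the complex with one exchanged halves once past its highest readings (an apparent first-order half-life). The summer readings give 15.3 h, which is longer than the spring value, although her scaling asks for 1.31 h. So he lets the end amount follow the early level, thinned by the fade.

I side with him. Carrying each run from its last reading to 30 h with his half-life, I get 5.72% for the spring charge and 9.53% for the summer charge, so by this estimate, with the starting complex the same in both, the amount rises with ligand.

The forecast takes his side with 5%, 8% and 11%, holding that “extra ligand doesn't accelerate this step”. Its last figure, for Monday's flask, is higher than my figure for the stronger summer charge, and there we differ.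

The flasks give 4.30%, 7.86% and 11.8%, so the forecast held and, from Tuesday's flask to Monday's, the amount rises with ligand.

    starting complex + incoming ligand ⇌ leaving ligand + complex with one exchanged (K = 0.790, k = 4.74 M⁻¹ h⁻¹)
    complex with one exchanged + incoming ligand ⇌ leaving ligand + complex with two exchanged (K = 0.431, k = 1.53 M⁻¹ h⁻¹)
    complex with one exchanged ⇌ isomer of the product (K = 12.3, k = 0.122 h⁻¹)
    incoming ligand ⇌ dormant form (K = 14.0, k = 0.0444 h⁻¹)
    incoming ligand → decomposition product (k = 2.18 × 10⁻⁴ h⁻¹)

Her chain has its place in Thursday's flask with the ligand as charged: the second exchange by itself, its way back not counted, halves the complex with one exchanged in 1.3 h, against 5.7 h for the forward path to the isomer of the product. From half time, the fade half-life takes Thursday's 15.3% to 7.75%, and that flask holds 7.86%. It takes Tuesday's 8.96% to 4.54%, and that flask holds 4.30%.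

All runs were generated by integration from invented constants, noise included.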